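Begin with the two runs and what is asked of the flask, which is alder carried on to 12 min.

| setting | alder | oak | flask |
|---|---|---|---|
| electrophile | 29 mM | 58 mM | 29 mM |
| free base | 14.5 mM | 14.5 mM | 14.5 mM |
| protonated nucleophile | 72.5 mM | 72.5 mM | 72.5 mM |
| remark | the very flask that is asked about, followed so far | run made earlier |  |
| time |  |  | 12 min |

- alder (time / min: electrophile / %, target / %): 0.667: 90.6, 9.5; 1.33: 80.2, 17.7; 2.00: 72.2, 25.9; 3.00: 60.5, 36.5; 4.00: 50.3, 47.0; 5.00: 41.8, 55.7
- oak (time / min: electrophile / %, target / %): 0.417: 95.3, 3.8; 1.33: 85.3, 12.8; 2.50: 73.2, 22.0; 4.00: 61.0, 33.5; 5.00: 54.1, 41.0; 6.00: 47.1, 46.3; 8.00: 36.8, 55.7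

(scatter of a reading: 0.5 percentage points)

1. part of the electrophile that has reacted at 12 min
2. share of the unused nucleophile that is free and not bound as protonated nucleophile, at 12 min

- the numbers in the tables scatter with a standard deviation of 0.5 percentage points
- the earlier runs do not show how much of nucleophile is bound; that part of a forecast is a guess

Let y be the electrophile left as a fraction of its charge, and draw √y against time: in alder it falls from 1 to 0.647 by 5.00 min, nearly straight. Read s = 0.0707 min⁻¹, the root slope: the fall of √y per minute, the constant of an apparent half-order law. Oak, with twice the charge, gives 0.0492 min⁻¹. Alder's s over that is 1.44, close to the root of the charge ratio, 1.41, so, with free base and protonated nucleophile charged alike in the two runs, scale s by that root.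

Freeze s and run straight on: 2.30% is left at 12 min. That link is weak, since oak's line bends. While oak's used electrophile goes from 22.6 mM to 36.7 mM, a range that overlaps the span alder has still to cross, from 16.9 mM used up towards its charge of 29 mM, oak's slope is 0.0436 min⁻¹, less than over oak's whole run, and this scales to 0.0617 min⁻¹ for alder. Start again from alder's last reading with this slope: 4.62% is left, so commit to c = 95.4%. The readings do not show the free share, so leave it open.

The forecast gives 88% and 22%, lower on c than this reckoning, and holds the runs “nearly first order in electrophile”.

The flask gives c = 93.4% and a free share of 6.39%.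

    acid set free → by-product carried off (k = 0.570 s⁻¹)
    nucleophile + acid set free ⇌ protonated nucleophile, settled at all times (K = 3.00 × 10⁵ L mol⁻¹)
    acid set free + free base ⇌ salt of the base (K = 72000 L mol⁻¹, k = 11.0 L mol⁻¹ s⁻¹)
    2 electrophile → homo dimer (k = 0.00330 L mol⁻¹ s⁻¹)
    electrophile + nucleophile → acid set free + target (k = 2.10 L mol⁻¹ s⁻¹)

In the flask, acid set free has a half-life of 1.2 s against by-product carried off, shorter than the 0.19 min of nucleophile in the target-making step at the charged concentrations. At 12 min the flask holds 0.0489 mM of acid set free beside 2.96 mM of nucleophile. Over the whole run the flask's root slope is 0.0620 min⁻¹. Scaled, as an assumption, by the root of the protonated nucleophile charge, it becomes 0.0477 min⁻¹ for the neighbour flask with 43 mM, its other charges and the time held, which reckons 18.3% of the electrophile left at 12 min, and that neighbour flask holds 19.0%.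

The runs stem from a simulated flask for an exercise, noise included.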